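The plan rests on cutting C12–C13, the bond that joins the C13 carbinol to C12, the allylic terminus of the C2–C11 pentaene and hence the fivefold-vinylogous α-carbon of the C1 lactone carbonyl. The key step exploits exactly this: the 2-methyldodecapentaenoate already esterified to O35 is deprotonated at its C12 methyl group and added to the C13 aldehyde at the other chain end (ATPH-mediated hypervinylogous aldol). One operation closes the 36-membered ring, forms C12–C13, creates C13 and resets the pentaene to all-E. The precursor is an open-chain C13-aldehyde ester with C21 and C27 masked as dimethyl ketals; the resulting 13R carbinol is then inverted.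

Key step: step 19

Remarks on the chemistry (assumptions):
- The target is made as the open-chain 21,27-diketo hexaol that is drawn; its δ-hydroxy ketone units may equilibrate with cyclic hemiketals of the same compound.
- Locants C1–C35 follow the macrolide chain (C1 = lactone carbonyl, O35 = lactone oxygen on C35); for the large intermediates the spatial arrangements at these locants coincide with those of the target unless stated.
- (2S,4S)-1,2:4,5-Diepoxypentane is taken as a purchasable C5 building block.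

Step 1
Reactants: 1 (2E,4E,6E)-octa-2,4,6-trienal
Product: 2 (2E,4E,6E,8E)-deca-2,4,6,8-tetraenal
Conditions: ylide (1.0 equiv), toluene, 80 °C; then I2 (cat.), CH2Cl2, rt, dark
Reagents that add atoms: (triphenylphosphoranylidene)acetaldehyde, O=CC=P(c1ccccc1)(c1ccccc1)c1ccccc1
Why: Wittig olefination with the stabilised formyl ylide should extend the trienal by one E-configured ene, and iodine equilibrates the tetraenal to the all-E isomer.

Step 2
Reactants: 2 (2E,4E,6E,8E)-deca-2,4,6,8-tetraenal
Product: 3 ethyl (2E,4E,6E,8E,10E)-2-methyldodeca-2,4,6,8,10-pentaenoate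
Conditions: CH2Cl2, rt, dark
Reagents that add atoms: ethyl 2-(triphenylphosphoranylidene)propanoate, CCOC(=O)C(C)=P(c1ccccc1)(c1ccccc1)c1ccccc1
Why: Wittig olefination with the stabilised α-methyl ylide should form the trisubstituted C2=C3 bond with E geometry (ester trans to the chain).

Step 3
Reactants: 3 ethyl (2E,4E,6E,8E,10E)-2-methyldodeca-2,4,6,8,10-pentaenoate
Product: 4 (2E,4E,6E,8E,10E)-2-methyldodeca-2,4,6,8,10-pentaenoic acid
Conditions: LiOH, THF/MeOH/H2O, rt, dark; aq. HCl to pH 3
Reagents that add atoms: lithium hydroxide, [Li+].[OH-]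
Why: Saponification of the ethyl ester by hydroxide (acyl substitution) leaves the pentaene untouched when run cold and in the dark.

Step 4
Reactants: 5 rac-2-(propan-2-yl)oxirane
Product: 6 (2S)-2-(propan-2-yl)oxirane
Conditions: (S,S)-(salen)Co(III)OAc (0.5 mol %; the catalyst enantiomer that hydrolyses the R epoxide), H2O (0.55 equiv), neat, 0 °C to rt; distillation
Reagents that add atoms: none
Why: Jacobsen hydrolytic kinetic resolution hydrolyses the R epoxide selectively, so the volatile S epoxide that later becomes C35 is recovered by distillation.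

Step 5
Reactants: 7 1,3-dithiane; 8 1,6-dibromohexane
Product: 10 2-(6-bromohexyl)-1,3-dithiane, via 2-lithio-1,3-dithiane 9 (not isolated)
Conditions: n-BuLi, THF, −30 °C; then 8 (3 equiv), −78 to −20 °C
Reagents that add atoms: none
Why: Corey–Seebach alkylation, in which the dithiane anion displaces one bromide of the dibromide used in excess, which suppresses double alkylation.

Step 6
Reactants: 10 2-(6-bromohexyl)-1,3-dithiane; 6 (2S)-2-(propan-2-yl)oxirane
Product: 12 (3R)-10-(1,3-dithian-2-yl)-2-methyldecan-3-ol, via Grignard reagent 11 (not isolated)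
Conditions: Mg, THF, 40 °C; then CuI (10 mol %), 6, −30 to 0 °C; aq. NH4Cl
Reagents that add atoms: none
Why: Copper-catalysed Grignard opening of the epoxide at its CH2 terminus (SN2) leaves the stereocentre untouched and gives the 35R carbinol.

Step 7
Reactants: 13 tert-butyl 2-[(4R,6R)-6-(cyanomethyl)-2,2-dimethyl-1,3-dioxan-4-yl]acetate
Product: 14 2-[(4R,6S)-6-(2-hydroxyethyl)-2,2-dimethyl-1,3-dioxan-4-yl]acetonitrile
Conditions: LiBH4, MeOH (2 equiv), THF, 0 to 40 °C
Reagents that add atoms: none
Why: Chemoselective borohydride reduction takes the ester to the primary alcohol (future C13) and spares the nitrile and the acetonide that carries C15 and C17 from the chiral pool.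

Step 8
Reactants: 14 2-[(4R,6S)-6-(2-hydroxyethyl)-2,2-dimethyl-1,3-dioxan-4-yl]acetonitrile
Product: 15 2-[(4R,6S)-6-(2-{[tert-butyl(dimethyl)silyl]oxy}ethyl)-2,2-dimethyl-1,3-dioxan-4-yl]acetonitrile
Conditions: TBSCl, imidazole, DMF, rt
Reagents that add atoms: tert-butyldimethylsilyl chloride, CC(C)(C)[Si](C)(C)Cl
Why: Standard silylation of the primary alcohol.

Step 9
Reactants: 15 2-[(4R,6S)-6-(2-{[tert-butyl(dimethyl)silyl]oxy}ethyl)-2,2-dimethyl-1,3-dioxan-4-yl]acetonitrile
Product: 16 2-[(4S,6S)-6-(2-{[tert-butyl(dimethyl)silyl]oxy}ethyl)-2,2-dimethyl-1,3-dioxan-4-yl]acetaldehyde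
Conditions: DIBAL-H (1.2 equiv), toluene, −78 °C; aq. Rochelle salt, then pH 5 buffer
Reagents that add atoms: water, O
Why: Partial reduction of the nitrile by DIBAL-H stops at the aluminium imine, which is hydrolysed on work-up to the C19 aldehyde.

Step 10
Reactants: 16 2-[(4S,6S)-6-(2-{[tert-butyl(dimethyl)silyl]oxy}ethyl)-2,2-dimethyl-1,3-dioxan-4-yl]acetaldehyde
Product: 17 tert-butyl(dimethyl)(2-{(4S,6S)-2,2-dimethyl-6-[(2RS)-oxiran-2-ylmethyl]-1,3-dioxan-4-yl}ethoxy)silane (C19 epimer mixture)
Conditions: Me3S+ I−, n-BuLi, THF, −10 °C to rt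
Reagents that add atoms: trimethylsulfonium iodide, C[S+](C)C.[I-]
Why: Corey–Chaykovsky epoxidation transfers a methylene (C20) to the aldehyde; no facial control is needed because the next step selects the epimer.

Step 11
Reactants: 17 tert-butyl(dimethyl)(2-{(4S,6S)-2,2-dimethyl-6-[(2RS)-oxiran-2-ylmethyl]-1,3-dioxan-4-yl}ethoxy)silane
Product: 18 tert-butyl(dimethyl)(2-{(4S,6S)-2,2-dimethyl-6-[(2R)-oxiran-2-ylmethyl]-1,3-dioxan-4-yl}ethoxy)silane
Conditions: (R,R)-(salen)Co(III)OAc (2 mol %; the catalyst enantiomer that hydrolyses the 19S epimer), H2O (0.55 equiv), THF (minimal), 0 °C to rt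
Reagents that add atoms: none
Why: Jacobsen hydrolytic kinetic resolution under catalyst control hydrolyses the 19S epoxide and leaves the 19R epoxide (17,19-anti).

Step 12
Reactants: 12 (3R)-10-(1,3-dithian-2-yl)-2-methyldecan-3-ol; 19 (2S,4S)-1,2:4,5-diepoxypentane
Product: 21 (2S)-1-{2-[(8R)-8-hydroxy-9-methyldecyl]-1,3-dithian-2-yl}-3-[(2S)-oxiran-2-yl]propan-2-ol, via dilithio alkoxide-dithianide 20 (not isolated)
Conditions: t-BuLi (2.1 equiv), THF–HMPA (10:1), −78 °C; then 19 (3 equiv), −78 to −40 °C; aq. NH4Cl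
Reagents that add atoms: none
Why: Corey–Seebach coupling, in which the dithiane anion opens one terminal epoxide of the C2-symmetric bis-epoxide (used in excess) at CH2; this fixes C25 and keeps the C22–C23 epoxide with its C23 centre.

Step 13
Reactants: 22 2-[tert-butyl(dimethyl)silyl]-1,3-dithiane; 18 tert-butyl(dimethyl)(2-{(4S,6S)-2,2-dimethyl-6-[(2R)-oxiran-2-ylmethyl]-1,3-dioxan-4-yl}ethoxy)silane; 21 (2S)-1-{2-[(8R)-8-hydroxy-9-methyldecyl]-1,3-dithian-2-yl}-3-[(2S)-oxiran-2-yl]propan-2-ol
Product: 26 C13–C35 bis(dithiane) triol (13-O-TBS; 15,17-O-isopropylidene; 19-O-TBS; 23,25,35-triol), via 2-lithio-2-silyl-1,3-dithiane 23 (not isolated), via lithium alkoxide adduct 24 (not isolated), via Brook-rearranged dithianyllithium 25 (not isolated)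
Conditions: 22, t-BuLi, Et2O, −78 to −45 °C; 18, −78 to −25 °C; then dilithium alkoxide of 21 (n-BuLi, 2 equiv, THF, −78 °C) in THF–HMPA, −78 °C to rt; aq. NH4Cl
Reagents that add atoms: none
Why: Three-component anion relay coupling, in which the silyl dithiane anion opens epoxide 18 at C20, HMPA triggers the 1,4-Brook rearrangement that moves silicon to O19 and regenerates a dithiane anion, and this opens epoxide 21 at C22; C19 and C23 come unchanged from the epoxides.

Step 14
Reactants: 26 C13–C35 bis(dithiane) triol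
Product: 27 C13–C35 bis(dithiane) 23,25-acetonide (35-OH free)
Conditions: 2,2-dimethoxypropane, PPTS (cat.), CH2Cl2, 0 °C to rt
Reagents that add atoms: 2,2-dimethoxypropane, COC(C)(C)OC
Why: Acid-catalysed transketalisation protects the 23,25-anti diol as its acetonide while the isolated, hindered C35 hydroxyl stays free.

Step 15
Reactants: 27 C13–C35 bis(dithiane) 23,25-acetonide
Product: 28 C13–C35 21,21:27,27-bis(dimethyl ketal) (35-OH free)
Conditions: PhI(OCOCF3)2 (2.4 equiv), anhydrous MeOH/CH2Cl2, 2,6-lutidine, −20 to 0 °C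
Reagents that add atoms: methanol, CO
Why: Oxidative dethioacetalisation with a hypervalent iodine reagent in methanol exchanges both dithianes for dimethyl ketals, a base-stable mask that the final acid step removes.

Step 16
Reactants: 28 C13–C35 21,21:27,27-bis(dimethyl ketal); 4 (2E,4E,6E,8E,10E)-2-methyldodeca-2,4,6,8,10-pentaenoic acid
Product: 30 seco ester (O35 pentaenoate; 13-O-TBS), via mixed anhydride 29 (not isolated)
Conditions: 4, 2,4,6-trichlorobenzoyl chloride, Et3N, THF, rt; then 28, DMAP, toluene, rt, dark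
Reagents that add atoms: none
Why: Yamaguchi esterification through the mixed anhydride acylates the only free hydroxyl (C35) with retention of configuration.

Step 17
Reactants: 30 seco ester (O35 pentaenoate; 13-O-TBS)
Product: 31 seco ester 13-ol
Conditions: HF·pyridine, pyridine (excess), THF, 0 °C
Reagents that add atoms: none
Why: Buffered fluoride desilylation cleaves the primary silyl ether much faster than the hindered secondary one at O19.

Step 18
Reactants: 31 seco ester 13-ol
Product: 32 seco aldehyde (C13 CHO; O35 pentaenoate)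
Conditions: Dess–Martin periodinane, NaHCO3, CH2Cl2, 0 °C to rt, dark
Reagents that add atoms: none
Why: Dess–Martin oxidation gives the β-alkoxy aldehyde under buffered, non-basic conditions that spare the pentaene and the ketals.

Step 19
Reactants: 32 seco aldehyde (C13 CHO; O35 pentaenoate)
Product: 34 protected macrolactone 13R-ol, via ATPH-bound lithium polyenolate 33 (not isolated)
Conditions: ATPH [aluminium tris(2,6-diphenylphenoxide), 3.3 equiv], toluene, −78 °C; slow addition to LTMP (2.5 equiv), THF, −78 °C, final 0.002 M; aq. NH4Cl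
Reagents that add atoms: none
Why: Proposed new method: ATPH binds the aldehyde and the ester carbonyl and its aryloxide walls bury C2 and the C14 methylene, so LTMP can only remove a proton from the exposed C12 methyl group, and the polyenolate 33 then attacks the ATPH-activated C13 aldehyde through its free, highest-coefficient terminus C12 in an open transition state. The closest known reaction type is the Yamamoto vinylogous aldol reaction in its intramolecular, macrolactone-forming variant (remote γ-carbon of conjugated esters), here carried through five vinylogous positions. The 36-membered ring closes by 36-exo-trig addition to the C13 carbonyl with the C11=C12 enolate bond inside the ring (enol-endo). C13 is controlled by C15: without chelation, the dipole-minimised Felkin-type (polar 1,3-anti) arrangement of the cis-dioxane places the incoming C12 anti to O15, which should give the 13R (13,15-anti) carbinol that step 20 inverts. The step needs ω- over α/γ-regioselectivity (secured by the ATPH pocket), ring closure over oligomerisation (high dilution, rigid polyene rod) and anti facial selectivity (rigid acetonide, monodentate ATPH); any 13S epimer formed already has the final configuration and can bypass step 20. The C2–C11 double bonds re-form from the s-trans polyenolate, so E/Z isomers of 32 should converge on the all-E pentaene.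

Step 20
Reactants: 34 protected macrolactone 13R-ol
Product: 35 protected macrolactone 13S-formate
Conditions: PPh3, DIAD, HCO2H, toluene, −20 to 0 °C, dark
Reagents that add atoms: formic acid, OC=O
Why: Mitsunobu reaction, in which SN2 displacement of the activated C13 oxygen by formate inverts C13 to the 13S (13,15-syn) configuration.

Step 21
Reactants: 35 protected macrolactone 13S-formate
Product: 36 CNP0167014.1 (target)
Conditions: aq. HF (48%), MeCN, 0 °C to rt; then Dowex 50WX8 (H+), MeOH–H2O (9:1), rt, dark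
Reagents that add atoms: water, O
Why: Acidic global deprotection, in which fluoride removes the silyl ether and aqueous acid hydrolyses the formate, both acetonides and both dimethyl ketals without touching any stereocentre.

Compound list
1 | (2E,4E,6E)-octa-2,4,6-trienal | C/C=C/C=C/C=C/C=O | starting material
2 | (2E,4E,6E,8E)-deca-2,4,6,8-tetraenal | C/C=C/C=C/C=C/C=C/C=O | intermediate
3 | ethyl (2E,4E,6E,8E,10E)-2-methyldodeca-2,4,6,8,10-pentaenoate | C/C=C/C=C/C=C/C=C/C=C(\C)C(=O)OCC | intermediate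
4 | (2E,4E,6E,8E,10E)-2-methyldodeca-2,4,6,8,10-pentaenoic acid (C1–C12) | C/C=C/C=C/C=C/C=C/C=C(\C)C(=O)O | intermediate
5 | rac-2-(propan-2-yl)oxirane | CC(C)C1CO1 | starting material
6 | (2S)-2-(propan-2-yl)oxirane | CC(C)[C@H]1CO1 | intermediate
7 | 1,3-dithiane | C1CSCSC1 | starting material
8 | 1,6-dibromohexane | BrCCCCCCBr | starting material
9 | 2-lithio-1,3-dithiane (not isolated) | [Li]C1SCCCS1 | intermediate
10 | 2-(6-bromohexyl)-1,3-dithiane | BrCCCCCCC1SCCCS1 | intermediate
11 | [6-(1,3-dithian-2-yl)hexyl]magnesium bromide (not isolated) | Br[Mg]CCCCCCC1SCCCS1 | intermediate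
12 | (3R)-10-(1,3-dithian-2-yl)-2-methyldecan-3-ol (C27–C35; carbinol = C35) | CC(C)[C@H](O)CCCCCCCC1SCCCS1 | intermediate
13 | tert-butyl 2-[(4R,6R)-6-(cyanomethyl)-2,2-dimethyl-1,3-dioxan-4-yl]acetate (C13–C19, syn-acetonide) | CC(C)(C)OC(=O)C[C@H]1C[C@@H](CC#N)OC(C)(C)O1 | starting material
14 | 2-[(4R,6S)-6-(2-hydroxyethyl)-2,2-dimethyl-1,3-dioxan-4-yl]acetonitrile | OCC[C@H]1C[C@@H](CC#N)OC(C)(C)O1 | intermediate
15 | 2-[(4R,6S)-6-(2-{[tert-butyl(dimethyl)silyl]oxy}ethyl)-2,2-dimethyl-1,3-dioxan-4-yl]acetonitrile | CC(C)(C)[Si](C)(C)OCC[C@H]1C[C@@H](CC#N)OC(C)(C)O1 | intermediate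
16 | 2-[(4S,6S)-6-(2-{[tert-butyl(dimethyl)silyl]oxy}ethyl)-2,2-dimethyl-1,3-dioxan-4-yl]acetaldehyde (CHO = C19) | CC(C)(C)[Si](C)(C)OCC[C@H]1C[C@@H](CC=O)OC(C)(C)O1 | intermediate
17 | tert-butyl(dimethyl)(2-{(4S,6S)-2,2-dimethyl-6-[(2RS)-oxiran-2-ylmethyl]-1,3-dioxan-4-yl}ethoxy)silane (C19 epimers) | CC(C)(C)[Si](C)(C)OCC[C@H]1C[C@@H](CC2CO2)OC(C)(C)O1 | intermediate
18 | tert-butyl(dimethyl)(2-{(4S,6S)-2,2-dimethyl-6-[(2R)-oxiran-2-ylmethyl]-1,3-dioxan-4-yl}ethoxy)silane (C13–C20; 15S,17S,19R) | CC(C)(C)[Si](C)(C)OCC[C@H]1C[C@@H](C[C@@H]2CO2)OC(C)(C)O1 | intermediate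
19 | (2S,4S)-1,2:4,5-diepoxypentane (C22–C26) | C1O[C@H]1C[C@H]1CO1 | starting material
20 | dilithio derivative of 12 (lithium alkoxide, 2-lithiodithiane; not isolated) | CC(C)[C@H](O[Li])CCCCCCCC1([Li])SCCCS1 | intermediate
21 | (2S)-1-{2-[(8R)-8-hydroxy-9-methyldecyl]-1,3-dithian-2-yl}-3-[(2S)-oxiran-2-yl]propan-2-ol (C22–C35; 23S,25S,35R) | CC(C)[C@H](O)CCCCCCCC1(C[C@@H](O)C[C@H]2CO2)SCCCS1 | intermediate
22 | 2-[tert-butyl(dimethyl)silyl]-1,3-dithiane (C21 linchpin) | CC(C)(C)[Si](C)(C)C1SCCCS1 | starting material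
23 | 2-lithio-2-[tert-butyl(dimethyl)silyl]-1,3-dithiane (not isolated) | [Li]C1([Si](C)(C)C(C)(C)C)SCCCS1 | intermediate
24 | lithium C19 alkoxide from 23 and 18, silicon still on the dithiane carbon C21 (not isolated) | CC(C)(C)[Si](C)(C)OCC[C@H]1C[C@@H](C[C@@H](O[Li])CC2([Si](C)(C)C(C)(C)C)SCCCS2)OC(C)(C)O1 | intermediate
25 | 19-O-TBS 2-lithiodithiane after 1,4-Brook rearrangement (not isolated) | CC(C)(C)[Si](C)(C)OCC[C@H]1C[C@@H](C[C@@H](O[Si](C)(C)C(C)(C)C)CC2([Li])SCCCS2)OC(C)(C)O1 | intermediate
26 | C13–C35 chain: 13-O-TBS; 15S,17S-O-isopropylidene; 19R-O-TBS; C21 and C27 as 1,3-dithianes; 23S,25S,35R-triol | CC(C)(C)[Si](C)(C)OCC[C@H]1C[C@@H](C[C@@H](O[Si](C)(C)C(C)(C)C)CC2(C[C@@H](O)C[C@H](O)CC3(CCCCCCC[C@@H](O)C(C)C)SCCCS3)SCCCS2)OC(C)(C)O1 | intermediate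
27 | as 26, with the 23,25-anti diol as acetonide; 35R-OH free | CC(C)(C)[Si](C)(C)OCC[C@H]1C[C@@H](C[C@@H](O[Si](C)(C)C(C)(C)C)CC2(C[C@@H]3C[C@@H](CC4(CCCCCCC[C@@H](O)C(C)C)SCCCS4)OC(C)(C)O3)SCCCS2)OC(C)(C)O1 | intermediate
28 | as 27, with C21 and C27 as dimethyl ketals; 35R-OH free | CC(C)(C)[Si](C)(C)OCC[C@H]1C[C@@H](C[C@@H](O[Si](C)(C)C(C)(C)C)CC(OC)(OC)C[C@@H]2C[C@@H](CC(OC)(OC)CCCCCCC[C@@H](O)C(C)C)OC(C)(C)O2)OC(C)(C)O1 | intermediate
29 | mixed anhydride of 4 with 2,4,6-trichlorobenzoic acid (not isolated) | C/C=C/C=C/C=C/C=C/C=C(\C)C(=O)OC(=O)c1c(Cl)cc(Cl)cc1Cl | intermediate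
30 | seco ester: 28 acylated at O35 by the all-E 2-methyldodecapentaenoyl group; 13-O-TBS | CC(C)(C)[Si](C)(C)OCC[C@H]1C[C@@H](C[C@@H](O[Si](C)(C)C(C)(C)C)CC(OC)(OC)C[C@@H]2C[C@@H](CC(OC)(OC)CCCCCCC[C@@H](OC(=O)/C(C)=C/C=C/C=C/C=C/C=C/C)C(C)C)OC(C)(C)O2)OC(C)(C)O1 | intermediate
31 | seco ester with free primary 13-OH | OCC[C@H]1C[C@@H](C[C@@H](O[Si](C)(C)C(C)(C)C)CC(OC)(OC)C[C@@H]2C[C@@H](CC(OC)(OC)CCCCCCC[C@@H](OC(=O)/C(C)=C/C=C/C=C/C=C/C=C/C)C(C)C)OC(C)(C)O2)OC(C)(C)O1 | intermediate
32 | seco aldehyde: C13 CHO, O35 pentaenoate with C12 methyl | O=CC[C@H]1C[C@@H](C[C@@H](O[Si](C)(C)C(C)(C)C)CC(OC)(OC)C[C@@H]2C[C@@H](CC(OC)(OC)CCCCCCC[C@@H](OC(=O)/C(C)=C/C=C/C=C/C=C/C=C/C)C(C)C)OC(C)(C)O2)OC(C)(C)O1 | intermediate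
33 | lithium polyenolate of 32 (C1 enolate through C11=C12, ATPH on both carbonyl oxygens; not isolated) | O=CC[C@H]1C[C@@H](C[C@@H](O[Si](C)(C)C(C)(C)C)CC(OC)(OC)C[C@@H]2C[C@@H](CC(OC)(OC)CCCCCCC[C@@H](OC(O[Li])=C(C)C=CC=CC=CC=CC=C)C(C)C)OC(C)(C)O2)OC(C)(C)O1 | intermediate
34 | protected 36-membered macrolactone, 13R-OH (13,15-anti); 15,17- and 23,25-acetonides; 19-O-TBS; 21,27-bis(dimethyl ketal); all-E pentaene | O[C@H]1C[C@H]2C[C@@H](C[C@@H](O[Si](C)(C)C(C)(C)C)CC(OC)(OC)C[C@@H]3C[C@@H](CC(OC)(OC)CCCCCCC[C@@H](OC(=O)/C(C)=C/C=C/C=C/C=C/C=C/C1)C(C)C)OC(C)(C)O3)OC(C)(C)O2 | intermediate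
35 | as 34, with C13 inverted: 13S-O-formate (13,15-syn) | O=CO[C@@H]1C[C@H]2C[C@@H](C[C@@H](O[Si](C)(C)C(C)(C)C)CC(OC)(OC)C[C@@H]3C[C@@H](CC(OC)(OC)CCCCCCC[C@@H](OC(=O)/C(C)=C/C=C/C=C/C=C/C=C/C1)C(C)C)OC(C)(C)O3)OC(C)(C)O2 | intermediate
36 | CNP0167014.1: (3E,5E,7E,9E,11E,14S,16S,18S,20R,24S,26S,36R)-14,16,18,20,24,26-hexahydroxy-3-methyl-36-(propan-2-yl)-1-oxacyclohexatriaconta-3,5,7,9,11-pentaene-2,22,28-trione (chain locants 13S,15S,17S,19R,23S,25S,35R) | C\C1=C/C=C/C=C/C=C/C=C/C[C@H](O)C[C@H](O)C[C@H](O)C[C@@H](O)CC(=O)C[C@@H](O)C[C@H](O)CC(=O)CCCCCCC[C@H](C(C)C)OC1=O | target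

Total step count: 21. Longest linear sequence: 14 steps (steps 7–11, then 13–21).

Steps most likely to fail

Step 19 (the labelled step). The polyenolate may be formed or may react at a position other than C12, the aldehyde may be enolised with β-elimination of the dioxane oxygen, chains may oligomerise instead of closing the 36-membered ring, or the facial selectivity at C13 may be poor. The fallback uses known chemistry and moves the ring closure to the C10=C11 alkene. It sets out from aldehyde 32. Brown allylation with (−)-B-allyldiisopinocampheylborane (Et2O, −78 °C, non-basic oxidative work-up) should add the C12 carbon under reagent control and give the 13S homoallylic alcohol F1. Ring-closing olefin metathesis of F1 (Hoveyda–Grubbs second-generation catalyst, toluene, high dilution) between the new vinyl group and the terminal C10=C11 propenyl end of the pentaenoate, with loss of propene, should give the protected 13S macrolactone alcohol F2. F2 already has the final C13 configuration and, under the conditions of step 21, comes back to the route at 36.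

Step 20. The activated C13 oxygen lies next to the C12 methylene that is allylic to the pentaene, so E2 elimination towards a hexaene may compete with substitution, and inversion may be incomplete. The fallback replaces substitution by a redox pair and also takes any mixture of C13 epimers. It sets out from 34: buffered Dess–Martin oxidation should give the 13-ketone F3, which is reduced without purification by Zn(BH4)2 (Et2O, −30 °C). Chelation between the C13 carbonyl and O15 and the polar 1,3-model both direct hydride to the face that gives the 13,15-syn alcohol, the 13S macrolactone alcohol F2. Under the conditions of step 21, F2 comes back to the route at 36.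

Step 13. The one-flask relay may suffer from premature or incomplete silyl migration, proton transfer between the anions, or slow opening of the dialkoxide-bearing epoxide. The fallback is the stepwise Corey–Seebach double alkylation. It sets out from epoxide 18 and 1,3-dithiane 7: 2-lithio-1,3-dithiane opens 18 at C20 to give the C13–C21 dithianyl carbinol F4; silylation (TBSOTf, 2,6-lutidine) gives its 19-O-TBS ether F5; lithiation of F5 (t-BuLi, THF–HMPA, −78 °C) and addition of the dilithium alkoxide of 21 opens the epoxide at C22 and comes back to the route at 26.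

Further compounds
F1 | step 19 | 13S homoallylic alcohol from allylation of 32 (allyl on C13; O35 pentaenoate retained) | C=CC[C@H](O)C[C@H]1C[C@@H](C[C@@H](O[Si](C)(C)C(C)(C)C)CC(OC)(OC)C[C@@H]2C[C@@H](CC(OC)(OC)CCCCCCC[C@@H](OC(=O)/C(C)=C/C=C/C=C/C=C/C=C/C)C(C)C)OC(C)(C)O2)OC(C)(C)O1
F2 | step 19 | protected macrolactone 13S-ol (C13 epimer of 34) | O[C@@H]1C[C@H]2C[C@@H](C[C@@H](O[Si](C)(C)C(C)(C)C)CC(OC)(OC)C[C@@H]3C[C@@H](CC(OC)(OC)CCCCCCC[C@@H](OC(=O)/C(C)=C/C=C/C=C/C=C/C=C/C1)C(C)C)OC(C)(C)O3)OC(C)(C)O2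
F3 | step 20 | protected macrolactone 13-ketone | O=C1C[C@H]2C[C@@H](C[C@@H](O[Si](C)(C)C(C)(C)C)CC(OC)(OC)C[C@@H]3C[C@@H](CC(OC)(OC)CCCCCCC[C@@H](OC(=O)/C(C)=C/C=C/C=C/C=C/C=C/C1)C(C)C)OC(C)(C)O3)OC(C)(C)O2
F4 | step 13 | C13–C21 dithianyl carbinol (19R-OH; 2-H dithiane at C21) | CC(C)(C)[Si](C)(C)OCC[C@H]1C[C@@H](C[C@@H](O)CC2SCCCS2)OC(C)(C)O1
F5 | step 13 | 19-O-TBS ether of F4 | CC(C)(C)[Si](C)(C)OCC[C@H]1C[C@@H](C[C@@H](O[Si](C)(C)C(C)(C)C)CC2SCCCS2)OC(C)(C)O1
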